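Atoms are numbered as in the target decalin throughout (ring A = C1–C5 and C10, ring B = C5–C10, C11 = methylene carbon on C4, C15 = benzylic CH2), and the bicyclic intermediates carry the labels their atoms will have in the target. In the bicycles, "etheno bridge" means C4=C5, "ethano bridge" C1–C2 and "keto bridge" C8–C9.

## The problem

The target is a cis-fused decalin in which ring B carries four contiguous stereocentres, C5, C10, C9 and C8, and ring A carries the exocyclic methylene C4=C11 next to quaternary C5. C5 (angular methyl) and C9 (methyl plus the arylmethyl C15) are both quaternary, and the three methyl groups and H10 lie on one face while the arylmethyl group lies on the other, (5S,8S,9R,10R). There is no heteroatom on the decalin to relay stereochemistry, so the centres must control one another: C10 has to be fixed first in absolute terms, C9 and C5 are best set against it while the skeleton is rigid, and C8, a tertiary centre beside quaternary C9, is best set last. The 1,1-disubstituted alkene C4=C11 migrates into the ring under acid and would not survive hydrogenation, so it must appear late. The methyl ester would not survive a Grignard reagent or hot ylides and is best carried as an aryl bromide, with the phenol masked by a group that comes off under mild conditions. The enabling feature is that C5 sits next to a carbon (C4) that may be sp2 and oxygenated, and C8 may be a carbonyl. A bond drawn from C3 to C8 therefore turns the decalin into a bicyclo[2.2.2]octene whose atoms C6=C7–C8(O)–C3–C4=C5 form an oxy-Cope 1,5-diene, and that bicycle is the Diels–Alder adduct of a dearomatised phenol.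

## Retrosynthesis

**Aryl ester and phenol (30 ⇐ 29 ⇐ 28).** The phenol is unmasked last from MOM ether 29, and the ester C–C bond is cut back to aryl bromide 28. The bromide is inert to every base, organometallic and radical reagent used earlier, whereas an ester is not. The forward steps must leave C4=C11 alone, which a carbonylation under CO and a cold, dilute acetal exchange should do.

**C4=C11 (28 ⇐ 27).** The methylene is cut to the C4 ketone 27. This keeps the fragile alkene out of all but the last three steps, and C4 has no epimerisable neighbour because C5 is quaternary.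

**C8 methyl (27 ⇐ 26 ⇐ 25 ⇐ 24).** The C8–H bond and the C8–methyl bond are cut to give the C8 ketone 24, by way of methylene compounds 26 and 25. The C4 oxygen stays masked as a methyl enol ether in 24 and 25, so only C8 is olefinated. The reduction has to deliver hydrogen to C8 with the methyl ending cis to the C9 methyl, so a method under thermodynamic control is chosen over surface hydrogenation.

**Ring B (24 ⇐ 21).** The C5–C6 bond is cut and C3–C8 is reconnected, giving vinyl carbinol 21, a 2-vinylbicyclo[2.2.2]oct-5-en-2-ol. Compared with an aldol or alkylative closure of ring B, this cut forms the quaternary C5 and the cis ring fusion in one concerted event whose topology is fixed by the bicycle. It also leaves the C8 ketone and the C4 enol ether as differentiated handles. The forward reaction needs the vinyl group on the etheno side of C8.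

**C7–C8 (21 ⇐ 19 + 20).** The vinyl group is cut off to give ketone 19 and vinylmagnesium bromide 20. Ketone 19 cannot enolise (C9 is quaternary, C3 a bridgehead), so only addition is possible, and it must come from the etheno face.

**C9 substituents (19 ⇐ 17 ⇐ 11 + 15).** The C9–methyl and C9–C15 bonds are cut to give ketone 11 and benzylic bromide 15. C9 is the only enolisable position of 11, and the rigid bicycle offers two very different faces, so the order benzyl first, methyl second should put the methyl on the etheno side. Bromide 15 comes in three routine steps from 5-bromosalicylaldehyde 12 through 13 and 14.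

**Absolute configuration (11 ⇐ 8).** Ketone 11 is the (1R,4R) enantiomer of racemic ketone 8. It is resolved through the β-hydroxysulfoximine 10 formed with sulfoximine 9, which is recovered.

**The bicycle (8 ⇐ 7 ⇐ 6 ⇐ 3 + 4 ⇐ 1).** The C10–C1 and C3–C2 bonds are cut in a Diels–Alder sense to give the masked o-benzoquinone 5 (from phenol 3) and phenyl vinyl sulfone 4 as an ethylene equivalent. The phenol substitution pattern places the methyl on C5 and the methoxy group on C4 next to the carbonyl-side bridgehead. A cyclohexadiene plus ketene-equivalent route would give the wrong regiochemistry. The ketal oxygens and the sulfonyl group are removed reductively (6 → 7 → 8), and phenol 3 comes from aldehyde 1 by Baeyer–Villiger oxidation through formate 2.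

## Roads not taken

**Alternative 1:** Ring A would be annulated onto 3-methylcyclohex-2-en-1-one A1 by cutting C4–C5 and C1–C10. A copper-catalysed enantioselective conjugate addition of the chloropentenyl alane A2 (monovalent copper thiophene-2-carboxylate, Cu(O2CC4H3S), with a chiral phosphinamine ligand) sets C5, and the resulting C10 enolate then displaces chloride to give the cis-fused methylene decalone A3. This is the more economical opening. It is catalytic and asymmetric, needs no resolution, and reaches a decalin that already holds C5, C10 and the methylene in two operations, which the chosen plan cannot match. Its weak points lie after A3. C8 and the quaternary C9 still have to be built from the C9 ketone, by C8 methylation, a one-carbon homologation at C9, alkylation with a bromide such as 15 and reduction of the extra carbon to a methyl. The face selectivity of that quaternisation rests on the conformation of a flexible cis-decalin, and the acid-sensitive methylene rides through every one of those steps. Against this the chosen plan sets a C9 centre made on a rigid bicycle, a ring fusion fixed by orbital topology, and a methylene that appears only at the end, at the price of a resolution and a longer sequence.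

**Alternative 2:** Both rings would be closed at once by cutting C5–C10 and C3–C4, through an intramolecular Diels–Alder reaction of trienal A4 in which the (Z)-diene C10=C1–C2=C3 adds to the (E)-enal C4=C5 to give octalin aldehyde A5. The step is the most bond-forming of all the options and would carry the ester and the C8 and C9 centres through unchanged. For this target the difficulties are considerable. A4 needs the vicinal C8 and quaternary C9 centres built on an open chain. A (Z)-diene attached to a quaternary carbon reaches the s-cis geometry poorly and can escape by 1,5-hydrogen shift. The dienophile is trisubstituted, and the facial and endo/exo outcome depends on tether control alone. After cyclisation, C2=C3 must be reduced and the aldehyde turned into C4=C11, which costs about four steps. The chosen plan forms fewer bonds in its key step but starts from a far simpler precursor, and its stereochemical outcome is enforced by the bicycle and not by tether conformations.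

**Alternative 3:** Ring A would be closed last by cutting C4–C5. Monovalent gold (Ph3PAuCl with AgSbF6) activates the alkyne of silyl enol ether A6 for 6-exo-dig attack by C5, giving 6-oxo compound A7 with the methylene in place. This is better than the chosen plan in the endgame, since the methylene arises directly, no Wittig reaction is needed, and the ester can be present throughout. The cost is that A6 is a ring B cyclohexanone that already holds C8, C9 and C10, so the hard stereochemical problem is moved and not solved. The enol ether must be formed regioselectively at the tetrasubstituted C5=C6 position, and the C6 carbonyl, flanked by quaternary C5, must afterwards be removed in the presence of the alkene and the ester. The chosen plan builds its stereocentres in sequence from a simple phenol and has no oxygen to delete from ring B.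

Key step: step 13

Remarks on the chemistry:
- Compounds 6–8 are racemic. The SMILES of 6 and 7 show the enantiomer of the series that is carried on.
- Adduct 6 is expected as a mixture of regio- and stereoisomers at the sulfonyl-bearing bridge carbon. One isomer is drawn, and all converge on 8 after desulfonylation.
- Which sulfoximine adduct contains the (1R,4R) bicycle cannot be predicted. Compound 10 is defined as that diastereomer, to be assigned by X-ray crystallography.

## Route

Step 1
Reactants: 1 2,5-dimethoxy-4-methylbenzaldehyde
Product: 3 2,5-dimethoxy-4-methylphenol, via aryl formate 2 (not isolated)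
Conditions: mCPBA, CH2Cl2, 0 °C to rt; aq. NaHCO3 wash; then K2CO3 (cat.), MeOH, rt
Reagents that add atoms: 3-chloroperbenzoic acid (mCPBA), O=C(OO)c1cccc(Cl)c1
Why: Baeyer–Villiger (Dakin-type) oxidation of an electron-rich benzaldehyde, in which the ortho/para-methoxylated aryl group migrates; methanolysis of the formate then frees the phenol.

Step 2
Reactants: 3 2,5-dimethoxy-4-methylphenol; 4 phenyl vinyl sulfone
Product: 6 racemic 3,3,6-trimethoxy-5-methyl-7-(phenylsulfonyl)bicyclo[2.2.2]oct-5-en-2-one, via masked o-benzoquinone 5 (not isolated)
Conditions: PhI(OAc)2, 4 (excess), MeOH, slow addition of 3, rt to 50 °C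
Reagents that add atoms: methanol, CO
Why: Oxidative dearomatisation puts methoxide on the methoxy-bearing ortho carbon, and the resulting dienone is trapped in situ by Diels–Alder reaction with the sulfone (an ethylene equivalent) before it dimerises; the diene termini become bridgeheads C10 and C3, with the methoxy-bearing C4 next to the carbonyl-side bridgehead as the later [3,3] shift requires.

Step 3
Reactants: 6 sulfonyl keto-ketal
Product: 7 racemic 6-methoxy-5-methyl-7-(phenylsulfonyl)bicyclo[2.2.2]oct-5-en-2-one
Conditions: SmI2 (excess), THF–MeOH, rt
Reagents that add atoms: none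
Why: Samarium diiodide reduction of an α-alkoxy ketone, in which the ketyl expels each α-methoxy group in turn, a known way to strip the ketal from such adducts; the unactivated sulfone and the enol ether do not react without HMPA.

Step 4
Reactants: 7 sulfonyl ketone
Product: 8 racemic 6-methoxy-5-methylbicyclo[2.2.2]oct-5-en-2-one
Conditions: Na/Hg (6 %), Na2HPO4, MeOH–THF, −20 °C
Reagents that add atoms: none
Why: Reductive desulfonylation with buffered sodium amalgam (electron transfer to the arylsulfonyl group, C–S cleavage, protonation); the low temperature and buffer spare the isolated ketone, and no β-elimination is possible because C3 is a bridgehead.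

Step 5
Reactants: 8 racemic ketone; 9 (S)-N,S-dimethyl-S-phenylsulfoximine
Product: 10 β-hydroxysulfoximine of the (1R,4R) bicycle (C8 hydroxyl on the ethano side, sulfonimidoylmethyl group on the etheno side)
Conditions: 9, n-BuLi, THF, −78 °C; then 8, −78 °C; aq. NH4Cl; chromatographic separation of the two diastereomers
Reagents that add atoms: none
Why: Johnson sulfoximine resolution: the lithiated enantiopure sulfoximine adds to the ketone faster than it enolises it, from the less hindered etheno face, so each ketone enantiomer gives one diastereomer and the two should separate on silica.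

Step 6
Reactants: 10 β-hydroxysulfoximine
Product: 11 (1R,4R)-6-methoxy-5-methylbicyclo[2.2.2]oct-5-en-2-one
Conditions: toluene, 110 °C
Reagents that add atoms: none
Why: Thermal retro-addition of a β-hydroxysulfoximine returns the ketone as a single enantiomer and releases 9 for reuse; no stereocentre of the bicycle is touched.

Step 7
Reactants: 12 5-bromosalicylaldehyde
Product: 13 5-bromo-2-(methoxymethoxy)benzaldehyde
Conditions: MOMCl, i-Pr2NEt, CH2Cl2, 0 °C to rt
Reagents that add atoms: chloromethyl methyl ether (MOMCl), COCCl
Why: O-alkylation of a phenol to its MOM ether, which is stable to the bases, organometallics and radical conditions that follow.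

Step 8
Reactants: 13 aldehyde
Product: 14 [5-bromo-2-(methoxymethoxy)phenyl]methanol
Conditions: NaBH4, MeOH, 0 °C
Reagents that add atoms: none
Why: Borohydride reduction of an aromatic aldehyde; the aryl bromide and the acetal are inert.

Step 9
Reactants: 14 benzylic alcohol
Product: 15 4-bromo-2-(bromomethyl)-1-(methoxymethoxy)benzene
Conditions: CBr4, PPh3, CH2Cl2, 0 °C
Reagents that add atoms: carbon tetrabromide, BrC(Br)(Br)Br
Why: Appel bromination works under neutral conditions and so spares the acid-labile MOM ether.

Step 10
Reactants: 11 (1R,4R)-ketone; 15 benzylic bromide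
Product: 17 C9-monobenzyl ketone (benzyl on the etheno side expected; either C9 epimer serves), via lithium enolate 16 (not isolated)
Conditions: LDA, THF, −78 °C; then 15, −78 to 0 °C
Reagents that add atoms: none
Why: Enolate alkylation with a reactive benzylic bromide; C9 is the only enolisable position because C3 is a bridgehead, and the new C9 centre is provisional since it is planarised again in the next step.

Step 11
Reactants: 17 monobenzyl ketone
Product: 19 (1R,4S)-3-[5-bromo-2-(methoxymethoxy)benzyl]-6-methoxy-3,5-dimethylbicyclo[2.2.2]oct-5-en-2-one with the C9 methyl on the etheno side and the benzyl on the ethano side, via lithium enolate 18 (not isolated)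
Conditions: LDA, THF, −78 °C; then MeI, −78 to 0 °C
Reagents that add atoms: iodomethane, CI
Why: Second enolate alkylation, in which iodomethane approaches the face next to the etheno bridge because the inward hydrogens of the ethano bridge shield the other; the methyl therefore ends syn to C4=C5 and the benzyl is pushed to the ethano side, which sets C9 relative to the bridgeheads.

Step 12
Reactants: 19 dialkyl ketone; 20 vinylmagnesium bromide
Product: 21 2-vinylbicyclo[2.2.2]oct-5-en-2-ol: 3-[5-bromo-2-(methoxymethoxy)benzyl]-2-ethenyl-6-methoxy-3,5-dimethylbicyclo[2.2.2]oct-5-en-2-ol, vinyl and C9 methyl on the etheno side, hydroxyl and benzyl on the ethano side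
Conditions: 20, THF, 0 °C to rt; aq. NH4Cl
Reagents that add atoms: none
Why: Grignard 1,2-addition to a ketone that cannot enolise; the reagent approaches past the etheno bridge and the smaller C9 methyl, not past the ethano bridge and the benzyl group, placing the vinyl group over C4=C5.

Step 13
Reactants: 21 vinyl carbinol
Product: 24 cis-decal-8-one with C3=C4 methyl enol ether: 9-[5-bromo-2-(methoxymethoxy)benzyl]-4-methoxy-5,9-dimethyl-cis-decal-3-en-8-one (C5 methyl, C9 methyl and H10 on one face, benzyl on the other), via potassium alkoxide 22 (not isolated), via potassium enolate 23 (not isolated)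
Conditions: KH, 18-crown-6, THF, 0 to 45 °C; then aq. NH4Cl, −78 °C
Reagents that add atoms: none
Why: KH forms the tertiary alkoxide and the crown ether loosens its ion pair, which triggers the anionic oxy-Cope [3,3] shift of the diene C6=C7–C8–C3–C4=C5: C3–C8 breaks while C5–C6 forms, giving the C7=C8 enolate, which is protonated on work-up to the C8 ketone. The closest known reaction type is the anionic oxy-Cope rearrangement of 2-vinylbicyclo[2.2.2]oct-5-en-2-ols from masked o-benzoquinone adducts to cis-decalones. Ring B closes as a six-membered carbocycle by the sigmatropic C5–C6 bond through the boat-like six-centre transition state that the bicycle enforces, and ring A is simply the former cyclohexene ring, set free when C3–C8 breaks. The one new stereocentre, C5, is controlled by C10 through the bicyclic topology: C6 can only reach the face of C4=C5 that looks at the keto bridge, so the C5 methyl is forced cis to H10. The selectivity the step needs is that the vinyl group sits on the etheno side of C8, which step 12 secures, since the other epimer cannot reach the transition state. The products are differentiated at once, with C8 as a ketone and C4 as a methyl enol ether at C3=C4, and the aryl bromide and MOM ether are inert to the base.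

Step 14
Reactants: 24 cis-decal-8-one
Product: 25 8-methylene compound: 9-[5-bromo-2-(methoxymethoxy)benzyl]-4-methoxy-5,9-dimethyl-8-methylene-cis-decal-3-ene
Conditions: Ph3PCH3Br, KOt-Bu, toluene, 90 °C
Reagents that add atoms: methyltriphenylphosphonium bromide, C[P+](c1ccccc1)(c1ccccc1)c1ccccc1.[Br-]
Why: Wittig methylenation with the ylide at elevated temperature, as used for ketones beside quaternary carbons; the enol ether keeps C4 masked so only C8 reacts.

Step 15
Reactants: 25 enol ether
Product: 26 9-[5-bromo-2-(methoxymethoxy)benzyl]-5,9-dimethyl-8-methylene-cis-decal-4-one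
Conditions: oxalic acid (aq.), THF, rt
Reagents that add atoms: water, O
Why: Hydrolysis of a methyl enol ether (protonation at C3, collapse of the hemiketal) is much faster under these mild conditions than cleavage of the aryl MOM ether or migration of the C8 methylene.

Step 16
Reactants: 26 8-methylene-4-ketone
Product: 27 9-[5-bromo-2-(methoxymethoxy)benzyl]-5,8,9-trimethyl-cis-decal-4-one with the C8 methyl cis to the C9 and C5 methyls (configuration of the target at C5, C8, C9 and C10)
Conditions: Mn(dpm)3 (cat.), PhSiH3, t-BuOOH, i-PrOH, rt
Reagents that add atoms: none
Why: Hydrogen-atom-transfer hydrogenation (metal hydride H-atom transfer to the alkene, then H-atom delivery to the tertiary C8 radical) gives the more stable epimer: in the ring B chair that keeps the C9 benzyl equatorial, the C8 methyl cis to the C9 methyl is equatorial, whereas its epimer would be syn-axial to C1; the radical conditions leave the aryl bromide, ketone and MOM ether untouched, which surface hydrogenation would not guarantee.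

Step 17
Reactants: 27 C4 ketone
Product: 28 MOM-protected aryl bromide with C4=C11: 9-[5-bromo-2-(methoxymethoxy)benzyl]-5,8,9-trimethyl-4-methylene-cis-decalin
Conditions: Ph3PCH3Br, KOt-Bu, toluene, 90 °C
Reagents that add atoms: methyltriphenylphosphonium bromide, C[P+](c1ccccc1)(c1ccccc1)c1ccccc1.[Br-]
Why: Wittig methylenation of a ketone beside quaternary C5; no epimerisable centre adjoins C4, so the forcing conditions cost no stereochemistry.

Step 18
Reactants: 28 aryl bromide
Product: 29 methyl 4-(methoxymethoxy)-3-{[(5S,8S,9R,10R)-5,8,9-trimethyl-4-methylene-cis-decalin-9-yl]methyl}benzoate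
Conditions: Pd(OAc)2 (cat.), dppf, CO (1 atm), Et3N, MeOH–DMF, 80 °C
Reagents that add atoms: carbon monoxide, [C-]#[O+]; methanol, CO
Why: Palladium-catalysed methoxycarbonylation of an aryl bromide (oxidative addition, CO insertion, methanolysis of the acyl complex); the isolated 1,1-disubstituted alkene does not compete under CO.

Step 19
Reactants: 29 MOM ether
Product: 30 methyl 4-hydroxy-3-{[(5S,8S,9R,10R)-5,8,9-trimethyl-4-methylene-cis-decalin-9-yl]methyl}benzoate (the target)
Conditions: HCl (dilute), MeOH, 0 °C to rt
Reagents that add atoms: none
Why: Acid-catalysed acetal exchange of an aryl MOM ether with methanol; phenol is a good leaving group, so the cleavage runs under conditions too mild to protonate the C4=C11 alkene.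

## Compound list

1 | 2,5-dimethoxy-4-methylbenzaldehyde | COc1cc(C=O)c(OC)cc1C | starting material
2 | 2,5-dimethoxy-4-methylphenyl formate | COc1cc(OC=O)c(OC)cc1C | intermediate
3 | 2,5-dimethoxy-4-methylphenol | COc1cc(O)c(OC)cc1C | intermediate
4 | phenyl vinyl sulfone | C=CS(=O)(=O)c1ccccc1 | starting material
5 | 3,6,6-trimethoxy-4-methylcyclohexa-2,4-dien-1-one (masked o-benzoquinone) | COC1=CC(=O)C(OC)(OC)C=C1C | intermediate
6 | racemic 3,3,6-trimethoxy-5-methyl-7-(phenylsulfonyl)bicyclo[2.2.2]oct-5-en-2-one (sulfonyl syn to the etheno bridge drawn) | COC1=C(C)[C@@H]2C[C@H](S(=O)(=O)c3ccccc3)[C@H]1C(=O)C2(OC)OC | intermediate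
7 | racemic 6-methoxy-5-methyl-7-(phenylsulfonyl)bicyclo[2.2.2]oct-5-en-2-one | COC1=C(C)[C@@H]2C[C@H](S(=O)(=O)c3ccccc3)[C@H]1C(=O)C2 | intermediate
8 | racemic 6-methoxy-5-methylbicyclo[2.2.2]oct-5-en-2-one | COC1=C(C)C2CCC1C(=O)C2 | intermediate
9 | (S)-N,S-dimethyl-S-phenylsulfoximine | C[S@@](=O)(=NC)c1ccccc1 | starting material
10 | 6-methoxy-5-methyl-2-{[(S)-N-methyl-S-phenylsulfonimidoyl]methyl}bicyclo[2.2.2]oct-5-en-2-ol of the (1R,4R)-ketone series, hydroxyl syn to the ethano bridge | COC1=C(C)[C@@H]2CC[C@H]1[C@](O)(C[S@@](=O)(=NC)c3ccccc3)C2 | intermediate
11 | (1R,4R)-6-methoxy-5-methylbicyclo[2.2.2]oct-5-en-2-one | COC1=C(C)[C@@H]2CC[C@H]1C(=O)C2 | intermediate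
12 | 5-bromosalicylaldehyde | O=Cc1cc(Br)ccc1O | starting material
13 | 5-bromo-2-(methoxymethoxy)benzaldehyde | O=Cc1cc(Br)ccc1OCOC | intermediate
14 | [5-bromo-2-(methoxymethoxy)phenyl]methanol | OCc1cc(Br)ccc1OCOC | intermediate
15 | 4-bromo-2-(bromomethyl)-1-(methoxymethoxy)benzene | BrCc1cc(Br)ccc1OCOC | intermediate
16 | lithium enolate of 11 (C8=C9) | COC1=C(C)[C@@H]2CC[C@H]1C([O-])=C2.[Li+] | intermediate
17 | 3-[5-bromo-2-(methoxymethoxy)benzyl]-6-methoxy-5-methylbicyclo[2.2.2]oct-5-en-2-one, benzyl syn to the etheno bridge | COC1=C(C)[C@@H]2CC[C@H]1C(=O)[C@@H]2Cc3cc(Br)ccc3OCOC | intermediate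
18 | lithium enolate of 17 (C8=C9) | COC1=C(C)[C@@H]2CC[C@H]1C([O-])=C2Cc3cc(Br)ccc3OCOC.[Li+] | intermediate
19 | 3-[5-bromo-2-(methoxymethoxy)benzyl]-6-methoxy-3,5-dimethylbicyclo[2.2.2]oct-5-en-2-one, C3 methyl syn to the etheno bridge, benzyl syn to the ethano bridge | COC1=C(C)[C@@H]2CC[C@H]1C(=O)[C@@]2(C)Cc3cc(Br)ccc3OCOC | intermediate
20 | vinylmagnesium bromide | C=C[Mg]Br | starting material
21 | 3-[5-bromo-2-(methoxymethoxy)benzyl]-2-ethenyl-6-methoxy-3,5-dimethylbicyclo[2.2.2]oct-5-en-2-ol, vinyl and C3 methyl syn to the etheno bridge | COC1=C(C)[C@@H]2CC[C@H]1[C@](O)(C=C)[C@@]2(C)Cc3cc(Br)ccc3OCOC | intermediate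
22 | potassium alkoxide of 21 | COC1=C(C)[C@@H]2CC[C@H]1[C@]([O-])(C=C)[C@@]2(C)Cc3cc(Br)ccc3OCOC.[K+] | intermediate
23 | potassium C7=C8 enolate of 24 | COC1=CCC[C@@H]2[C@](C)(Cc3cc(Br)ccc3OCOC)C([O-])=CC[C@]12C.[K+] | intermediate
24 | 9-[5-bromo-2-(methoxymethoxy)benzyl]-4-methoxy-5,9-dimethyl-cis-decal-3-en-8-one (target configuration at C5, C9, C10) | COC1=CCC[C@@H]2[C@](C)(Cc3cc(Br)ccc3OCOC)C(=O)CC[C@]12C | intermediate
25 | 9-[5-bromo-2-(methoxymethoxy)benzyl]-4-methoxy-5,9-dimethyl-8-methylene-cis-decal-3-ene | COC1=CCC[C@@H]2[C@](C)(Cc3cc(Br)ccc3OCOC)C(=C)CC[C@]12C | intermediate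
26 | 9-[5-bromo-2-(methoxymethoxy)benzyl]-5,9-dimethyl-8-methylene-cis-decal-4-one | O=C1CCC[C@@H]2[C@](C)(Cc3cc(Br)ccc3OCOC)C(=C)CC[C@]12C | intermediate
27 | (5S,8S,9R,10R)-9-[5-bromo-2-(methoxymethoxy)benzyl]-5,8,9-trimethyl-cis-decal-4-one | O=C1CCC[C@@H]2[C@](C)(Cc3cc(Br)ccc3OCOC)[C@@H](C)CC[C@]12C | intermediate
28 | (5S,8S,9R,10R)-9-[5-bromo-2-(methoxymethoxy)benzyl]-5,8,9-trimethyl-4-methylene-cis-decalin | C=C1CCC[C@@H]2[C@](C)(Cc3cc(Br)ccc3OCOC)[C@@H](C)CC[C@]12C | intermediate
29 | methyl 4-(methoxymethoxy)-3-{[(5S,8S,9R,10R)-5,8,9-trimethyl-4-methylene-cis-decalin-9-yl]methyl}benzoate | C=C1CCC[C@@H]2[C@](C)(Cc3cc(C(=O)OC)ccc3OCOC)[C@@H](C)CC[C@]12C | intermediate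
30 | methyl 4-hydroxy-3-{[(5S,8S,9R,10R)-5,8,9-trimethyl-4-methylene-cis-decalin-9-yl]methyl}benzoate | C=C1CCC[C@@H]2[C@](C)(Cc3cc(C(=O)OC)ccc3O)[C@@H](C)CC[C@]12C | target

## Step count and risk

Total: 19 steps. Longest linear sequence: 16 steps (steps 1–6 and 10–19); the aryl fragment takes 3 steps (7–9).

**Step 13 (key step).** The most likely failure is a slow sigmatropic shift, because the new bond forms at a fully substituted, electron-rich alkene carbon. This would leave time for heterolytic cleavage of the C3–C8 bond and fragmentation to ring-opened material. Fallback: starting from 21, the alcohol is silylated (Me3SiOTf, Et3N) to the trimethylsilyl ether F1, which is rearranged thermally without any anion (diphenyl ether, about 230 °C) to the silyl enol ether F2. Desilylation with Bu4NF returns the route at 24.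

**Step 16.** The risk is poor diastereoselectivity at C8, since both faces of the C8 radical are flanked (C1 on one side, the C9 methyl on the other) and the thermodynamic preference may not be fully expressed. Fallback: starting from 26, the exocyclic alkene is moved into the ring with RhCl3·3H2O in ethanol to give the C7=C8 isomer F3. This is then hydrogenated under kinetic control with [Ir(cod)(PCy3)(py)]PF6 in CH2Cl2. In F3 the C9 and C5 methyls flank both alkene carbons on one face, so hydrogen should arrive from the other and give 27.

**Step 14.** The risk is enolisation of the hindered C8 ketone by the basic ylide instead of addition, leading to stalled conversion. Fallback: starting from 24, Me3SiCH2Li with CeCl3 (a small, weakly basic nucleophile) adds to give the β-hydroxysilane F4, and Peterson elimination with KH returns the route at 25.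

**Step 12.** The risks are sluggish addition to a carbonyl flanked by a quaternary and a bridgehead carbon, and erosion of facial selectivity, which would place the vinyl group on the ethano side where it cannot rearrange. Fallback: starting from 19, the slimmer ethynylmagnesium bromide is added to give the ethynyl carbinol F5, and semi-hydrogenation over Pd/CaCO3 poisoned with Pb(OAc)2 and quinoline returns the route at 21.

**Step 5.** The risks are incomplete chromatographic separation of the two sulfoximine adducts, or loss of facial selectivity in the addition, which would give four adducts. Fallback: starting from 8, NaBH4 reduction gives the racemic alcohol F6, and lipase-catalysed acylation (Candida antarctica lipase B, vinyl acetate) converts one enantiomer into the acetate F7. The component with the bridgehead configuration of 11 (the alcohol itself, or the alcohol from methanolysis of F7) is oxidised with Dess–Martin periodinane and returns the route at 11.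

**Step 19.** The risk is acid-induced migration of the C4=C11 double bond into ring A during acetal cleavage. Fallback: starting from 27, the MOM group is removed with HCl in methanol before the alkene exists, giving the phenol ketone F8. Wittig methylenation with excess ylide gives the bromophenol alkene F9, and the palladium-catalysed methoxycarbonylation is run last, returning at 30.

## Further compounds

F1 | step 13 | trimethylsilyl ether of 21 | COC1=C(C)[C@@H]2CC[C@H]1[C@](O[Si](C)(C)C)(C=C)[C@@]2(C)Cc3cc(Br)ccc3OCOC
F2 | step 13 | C7=C8 trimethylsilyl enol ether of 24 | COC1=CCC[C@@H]2[C@](C)(Cc3cc(Br)ccc3OCOC)C(O[Si](C)(C)C)=CC[C@]12C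
F3 | step 16 | 9-[5-bromo-2-(methoxymethoxy)benzyl]-5,8,9-trimethyl-cis-decal-7-en-4-one | O=C1CCC[C@@H]2[C@](C)(Cc3cc(Br)ccc3OCOC)C(C)=CC[C@]12C
F4 | step 14 | C8 tertiary alcohol bearing CH2SiMe3 (C8 configuration immaterial) | COC1=CCC[C@@H]2[C@](C)(Cc3cc(Br)ccc3OCOC)C(O)(C[Si](C)(C)C)CC[C@]12C
F5 | step 12 | 2-ethynyl analogue of 21 | COC1=C(C)[C@@H]2CC[C@H]1[C@](O)(C#C)[C@@]2(C)Cc3cc(Br)ccc3OCOC
F6 | step 5 | racemic 6-methoxy-5-methylbicyclo[2.2.2]oct-5-en-2-ol, hydroxyl syn to the ethano bridge (enantiomer of the 11 series drawn) | COC1=C(C)[C@@H]2CC[C@H]1[C@@H](O)C2
F7 | step 5 | acetate of one enantiomer of F6 (drawn in the 11 series) | COC1=C(C)[C@@H]2CC[C@H]1[C@@H](OC(C)=O)C2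
F8 | step 19 | (5S,8S,9R,10R)-9-(5-bromo-2-hydroxybenzyl)-5,8,9-trimethyl-cis-decal-4-one | O=C1CCC[C@@H]2[C@](C)(Cc3cc(Br)ccc3O)[C@@H](C)CC[C@]12C
F9 | step 19 | 4-bromo-2-{[(5S,8S,9R,10R)-5,8,9-trimethyl-4-methylene-cis-decalin-9-yl]methyl}phenol | C=C1CCC[C@@H]2[C@](C)(Cc3cc(Br)ccc3O)[C@@H](C)CC[C@]12C
A1 | alternative 1 | 3-methylcyclohex-2-en-1-one | CC1=CC(=O)CCC1
A2 | alternative 1 | (5-chloropent-1-en-2-yl)diisobutylalane | C=C(CCCCl)[Al](CC(C)C)CC(C)C
A3 | alternative 1 | cis-5-methyl-4-methylenedecal-9-one | C=C1CCC[C@@H]2C(=O)CCC[C@]12C
A4 | alternative 2 | acyclic (Z)-diene (E)-enal | C=C/C=C\[C@](C)(Cc1cc(C(=O)OC)ccc1OCOC)[C@@H](C)CC/C(C)=C/C=O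
A5 | alternative 2 | cis-fused octalin 4-carbaldehyde | O=C[C@H]1CC=C[C@@H]2[C@](C)(Cc3cc(C(=O)OC)ccc3OCOC)[C@@H](C)CC[C@]12C
A6 | alternative 3 | ring B tert-butyldimethylsilyl enol ether with pent-4-ynyl chain on C10 | C#CCCC[C@@H]1[C@](C)(Cc2cc(C(=O)OC)ccc2OCOC)[C@@H](C)CC(O[Si](C)(C)C(C)(C)C)=C1C
A7 | alternative 3 | 6-oxo derivative of the MOM-protected target | C=C1CCC[C@@H]2[C@](C)(Cc3cc(C(=O)OC)ccc3OCOC)[C@@H](C)CC(=O)[C@]12C
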